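The pyranone ring is disconnected at C3–C4. Because C3 is an unsubstituted CH2 and C2 a CH flanked by O1 and ring B, the O1–C2(H)–C3H2–C4(=O) segment is the formal adduct of an aldehyde C4–H across a C2=C3 aryl enol ether held ortho on ring A. An enantioselective Rh-catalysed intramolecular hydroacylation of this achiral aldehyde–enol ether therefore forms C3–C4, closes the pyranone and sets C2 in one operation. The precursor comes from Tebbe methylenation of an aryl ester and ortho-lithiation/formylation; the C5 methoxy group is finally unmasked by chelation to the C4 carbonyl.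

Key step: step 7

Remark: the sense of induction of the hydroacylation catalyst cannot be predicted for this substrate, so the enantiomer of DTBM-SEGPHOS needed for (2S) is fixed in the first screen; 1,2,3,4-tetramethoxybenzene and 2-hydroxy-6-methoxybenzaldehyde are taken as commercial.

Step 1
Reactants: 1 1,2,3,4-tetramethoxybenzene
Product: 4 2,3,4,5-tetramethoxyphenol, via (2,3,4,5-tetramethoxyphenyl)lithium 2 (not isolated), via dimethyl (2,3,4,5-tetramethoxyphenyl)boronate 3 (not isolated)
Conditions: n-BuLi, TMEDA, THF, 0 °C; B(OMe)3, −78 °C → rt; then AcOH, 30% aq. H2O2, 0 °C → rt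
Reagents that add atoms: hydrogen peroxide, OO
Why: Directed ortho-metalation next to a methoxy group (the two free positions of 1 are equivalent, so only one aryllithium can form), borylation and oxidative aryl shift from boron to oxygen should give the phenol as a single regioisomer.

Step 2
Reactants: 5 2-hydroxy-6-methoxybenzaldehyde
Product: 6 2-(benzyloxy)-6-methoxybenzaldehyde
Conditions: BnBr, K2CO3, DMF, rt
Reagents that add atoms: benzyl bromide, BrCc1ccccc1
Why: Williamson ether synthesis on the phenoxide; the aldehyde has no α-hydrogen and is inert to carbonate.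

Step 3
Reactants: 6 2-(benzyloxy)-6-methoxybenzaldehyde
Product: 7 2-(benzyloxy)-6-methoxybenzoic acid
Conditions: NaClO2, NaH2PO4, 2-methyl-2-butene, t-BuOH/H2O, rt
Reagents that add atoms: sodium chlorite, [Na+].[O-]Cl=O
Why: Pinnick oxidation converts the hindered, non-enolisable aldehyde into the acid, and the alkene scavenger intercepts HOCl before it can chlorinate the electron-rich ring.

Step 4
Reactants: 7 2-(benzyloxy)-6-methoxybenzoic acid; 4 2,3,4,5-tetramethoxyphenol
Product: 9 2,3,4,5-tetramethoxyphenyl 2-(benzyloxy)-6-methoxybenzoate, via 2-(benzyloxy)-6-methoxybenzoyl chloride 8 (not isolated)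
Conditions: (COCl)2, cat. DMF, CH2Cl2, 0 °C → rt, concentrate; then 4, Et3N, cat. DMAP, CH2Cl2, 0 °C → rt
Reagents that add atoms: none
Why: Nucleophilic acyl substitution through the acid chloride with DMAP catalysis should force esterification of the 2,6-disubstituted acid with the phenol.

Step 5
Reactants: 9 2,3,4,5-tetramethoxyphenyl 2-(benzyloxy)-6-methoxybenzoate
Product: 10 1-(benzyloxy)-3-methoxy-2-[1-(2,3,4,5-tetramethoxyphenoxy)ethenyl]benzene
Conditions: Tebbe reagent (toluene solution), cat. pyridine, THF, −40 °C → rt; aq. NaOH quench, basic alumina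
Reagents that add atoms: Tebbe reagent Cp2Ti(μ-CH2)(μ-Cl)AlMe2, C[Al-]1(C)C[Ti](C2C=CC=C2)(C2C=CC=C2)[Cl+]1
Why: Tebbe methylenation, in which the titanium methylidene adds to the ester carbonyl and the oxatitanacyclobutane collapses to the enol ether, is established for aryl benzoates; the benzyl and methyl ethers are inert and the basic work-up protects the acid-labile product.

Step 6
Reactants: 10 1-(benzyloxy)-3-methoxy-2-[1-(2,3,4,5-tetramethoxyphenoxy)ethenyl]benzene
Product: 12 2-({1-[2-(benzyloxy)-6-methoxyphenyl]ethenyl}oxy)-3,4,5,6-tetramethoxybenzaldehyde, via ring-A aryllithium 11 (not isolated)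
Conditions: n-BuLi, TMEDA, THF, −78 → −20 °C; DMF, −78 °C → rt; pH 7 phosphate buffer
Reagents that add atoms: N,N-dimethylformamide, CN(C)C=O
Why: Directed ortho-metalation, since the single ring-A C–H lies between the enol-ether oxygen and a methoxy group and should be lithiated faster than the singly activated ring-B positions or the benzylic CH2; DMF then formylates the aryllithium (Bouveault reaction) and the buffered work-up spares the enol ether.

Step 7
Reactants: 12 2-({1-[2-(benzyloxy)-6-methoxyphenyl]ethenyl}oxy)-3,4,5,6-tetramethoxybenzaldehyde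
Product: 13 (2S)-2-[2-(benzyloxy)-6-methoxyphenyl]-5,6,7,8-tetramethoxy-2,3-dihydro-4H-chromen-4-one
Conditions: [Rh(cod)Cl]2 (2.5 mol %), DTBM-SEGPHOS (5.5 mol %, enantiomer matched to the required 2S configuration), NaBArF4 (5 mol %), 4 Å MS, 1,4-dioxane, 80 °C
Reagents that add atoms: none
Why: Proposed new method: a cationic Rh(I)–bisphosphine should insert into the aldehyde C–H bond of 12 to give an acyl–Rh(III) hydride, the tethered 1,1-disubstituted enol ether coordinates, hydride migrates to the oxygen- and aryl-bearing alkene carbon (the future C2) while Rh binds the terminal CH2, and C–C reductive elimination from the seven-membered acyl–alkyl rhodacycle forms the C3–C4 bond and returns Rh(I). The closest known reaction types are the Rh-catalysed enantioselective endo-hydroacylation of ortho-allylbenzaldehydes carrying 1,1-disubstituted alkenes (to 3-substituted tetralones), of 2-(1-arylvinyl)benzaldehydes (to 3-arylindanones) and of N-vinyl heteroaryl carbaldehydes, where hydride is likewise delivered to a heteroatom-bearing alkene carbon; an aryl 1-arylvinyl ether giving a chroman-4-one has not been shown. The pyranone ring closes in the 6-endo-trig mode with respect to the alkene. The C2 stereocentre is set under catalyst control by the face of the prochiral enol ether to which the chiral ligand directs hydride transfer. The step needs 6-endo over 5-exo regioselectivity and insertion faster than decarbonylation: the exo path would require a tertiary alkyl–Rh bond and a quaternary carbon in a benzofuranone and is disfavoured by the 1,1-disubstitution, and the two ortho oxygen substituents of ring A hold the formyl group next to the alkene. Strictly anhydrous, non-protic conditions should keep the acid-labile enol ether intact.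

Step 8
Reactants: 13 (2S)-2-[2-(benzyloxy)-6-methoxyphenyl]-5,6,7,8-tetramethoxy-2,3-dihydro-4H-chromen-4-one
Product: 14 (2S)-5-hydroxy-2-(2-hydroxy-6-methoxyphenyl)-6,7,8-trimethoxy-2,3-dihydro-4H-chromen-4-one
Conditions: BCl3 (3 equiv), pentamethylbenzene (3 equiv), CH2Cl2, −78 → 0 °C; MeOH, then pH 7 buffer
Reagents that add atoms: none
Why: BCl3 cleaves the aryl benzyl ether at −78 °C (benzyl cation trapped by pentamethylbenzene) and, on warming, the C5 methoxy group alone through the six-membered boron chelate with the C4 carbonyl (chelation-controlled demethylation), and the base-free medium avoids retro-oxa-Michael epimerisation at C2.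

Compound list
1 | 1,2,3,4-tetramethoxybenzene | COc1ccc(OC)c(OC)c1OC | starting material
2 | (2,3,4,5-tetramethoxyphenyl)lithium | [Li]c1cc(OC)c(OC)c(OC)c1OC | intermediate
3 | dimethyl (2,3,4,5-tetramethoxyphenyl)boronate | COB(OC)c1cc(OC)c(OC)c(OC)c1OC | intermediate
4 | 2,3,4,5-tetramethoxyphenol | Oc1cc(OC)c(OC)c(OC)c1OC | intermediate
5 | 2-hydroxy-6-methoxybenzaldehyde | COc1cccc(O)c1C=O | starting material
6 | 2-(benzyloxy)-6-methoxybenzaldehyde | COc1cccc(OCc2ccccc2)c1C=O | intermediate
7 | 2-(benzyloxy)-6-methoxybenzoic acid | COc1cccc(OCc2ccccc2)c1C(=O)O | intermediate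
8 | 2-(benzyloxy)-6-methoxybenzoyl chloride | COc1cccc(OCc2ccccc2)c1C(=O)Cl | intermediate
9 | 2,3,4,5-tetramethoxyphenyl 2-(benzyloxy)-6-methoxybenzoate | COc1cccc(OCc2ccccc2)c1C(=O)Oc1cc(OC)c(OC)c(OC)c1OC | intermediate
10 | 1-(benzyloxy)-3-methoxy-2-[1-(2,3,4,5-tetramethoxyphenoxy)ethenyl]benzene | COc1cccc(OCc2ccccc2)c1C(=C)Oc1cc(OC)c(OC)c(OC)c1OC | intermediate
11 | [2-({1-[2-(benzyloxy)-6-methoxyphenyl]ethenyl}oxy)-3,4,5,6-tetramethoxyphenyl]lithium | COc1cccc(OCc2ccccc2)c1C(=C)Oc1c([Li])c(OC)c(OC)c(OC)c1OC | intermediate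
12 | 2-({1-[2-(benzyloxy)-6-methoxyphenyl]ethenyl}oxy)-3,4,5,6-tetramethoxybenzaldehyde | COc1cccc(OCc2ccccc2)c1C(=C)Oc1c(C=O)c(OC)c(OC)c(OC)c1OC | intermediate
13 | (2S)-2-[2-(benzyloxy)-6-methoxyphenyl]-5,6,7,8-tetramethoxy-2,3-dihydro-4H-chromen-4-one | COc1cccc(OCc2ccccc2)c1[C@@H]1CC(=O)c2c(OC)c(OC)c(OC)c(OC)c2O1 | intermediate
14 | (2S)-5-hydroxy-2-(2-hydroxy-6-methoxyphenyl)-6,7,8-trimethoxy-2,3-dihydro-4H-chromen-4-one | COc1cccc(O)c1[C@@H]1CC(=O)c2c(O)c(OC)c(OC)c(OC)c2O1 | target

Total step count: 8. Longest linear sequence: 7 steps (from 5 through steps 2–8).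

Steps most likely to fail

Step 7 (proposed new method). Decarbonylation of the acyl–Rh hydride may outpace insertion into the hindered, electron-rich enol ether, the enol ether may be cleaved by adventitious acid, or the facial selectivity of hydride transfer may be poor. The fallback uses known chemistry and closes the ring through the O1–C2 bond instead. It sets out from phenol 4: Friedel–Crafts/Fries acetylation ortho to the hydroxyl (Ac2O, BF3·OEt2, 80 °C) should give 1-(2-hydroxy-3,4,5,6-tetramethoxyphenyl)ethan-1-one F1. Claisen–Schmidt condensation with aldehyde 6 (KOH, EtOH, rt) should give (E)-3-[2-(benzyloxy)-6-methoxyphenyl]-1-(2-hydroxy-3,4,5,6-tetramethoxyphenyl)prop-2-en-1-one F2. NaOAc in refluxing EtOH isomerises the chalcone by intramolecular oxa-Michael addition to racemic 2-[2-(benzyloxy)-6-methoxyphenyl]-5,6,7,8-tetramethoxychroman-4-one F3. Preparative chiral-phase HPLC then separates the enantiomers, and the (2S)-enantiomer is compound 13, where the route is rejoined.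

Step 6. Regiocontrol of the deprotonation may be lost through benzylic lithiation of the benzyl ether followed by Wittig rearrangement, lithiation on ring B, or vinylic deprotonation with expulsion of the aryloxide. The fallback replaces deprotonation by halogen–metal exchange and sets out from phenol 4. NBS (CH2Cl2, −78 °C) brominates the only free ring position to give 2-bromo-3,4,5,6-tetramethoxyphenol F4. Acylation with acid chloride 8 (prepared from 7 as in step 4) gives 2-bromo-3,4,5,6-tetramethoxyphenyl 2-(benzyloxy)-6-methoxybenzoate F5. Tebbe methylenation as in step 5 gives 1-(benzyloxy)-2-[1-(2-bromo-3,4,5,6-tetramethoxyphenoxy)ethenyl]-3-methoxybenzene F6. Bromine–lithium exchange (n-BuLi, THF, −78 °C), which is faster than any deprotonation, followed by DMF then gives aldehyde 12.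

Step 8. The C2 configuration may erode through Lewis-acid-induced opening of the C2–O1 bond (the ring-B oxygen substituents stabilise a benzylic cation), or the C6 methoxy group next to the boron-bound O5 may also be cleaved. The fallback moves the demethylation ahead of the stereocentre and ends with a neutral hydrogenolysis. From aldehyde 12, MgI2·OEt2 (toluene/Et2O, rt → 50 °C) should cleave only the methoxy group ortho to the formyl group through the magnesium chelate, giving 2-({1-[2-(benzyloxy)-6-methoxyphenyl]ethenyl}oxy)-6-hydroxy-3,4,5-trimethoxybenzaldehyde F7. BnBr, K2CO3, DMF gives 2-(benzyloxy)-6-({1-[2-(benzyloxy)-6-methoxyphenyl]ethenyl}oxy)-3,4,5-trimethoxybenzaldehyde F8. The hydroacylation conditions of step 7 should give (2S)-5-(benzyloxy)-2-[2-(benzyloxy)-6-methoxyphenyl]-6,7,8-trimethoxy-2,3-dihydro-4H-chromen-4-one F9. H2, Pd/C, EtOAc, rt then removes both benzyl groups and gives target 14.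

Further compounds
F1 | step 7 | 1-(2-hydroxy-3,4,5,6-tetramethoxyphenyl)ethan-1-one | CC(=O)c1c(O)c(OC)c(OC)c(OC)c1OC
F2 | step 7 | (E)-3-[2-(benzyloxy)-6-methoxyphenyl]-1-(2-hydroxy-3,4,5,6-tetramethoxyphenyl)prop-2-en-1-one | COc1cccc(OCc2ccccc2)c1/C=C/C(=O)c1c(O)c(OC)c(OC)c(OC)c1OC
F3 | step 7 | racemic 2-[2-(benzyloxy)-6-methoxyphenyl]-5,6,7,8-tetramethoxy-2,3-dihydro-4H-chromen-4-one | COc1cccc(OCc2ccccc2)c1C1CC(=O)c2c(OC)c(OC)c(OC)c(OC)c2O1
F4 | step 6 | 2-bromo-3,4,5,6-tetramethoxyphenol | Oc1c(Br)c(OC)c(OC)c(OC)c1OC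
F5 | step 6 | 2-bromo-3,4,5,6-tetramethoxyphenyl 2-(benzyloxy)-6-methoxybenzoate | COc1cccc(OCc2ccccc2)c1C(=O)Oc1c(Br)c(OC)c(OC)c(OC)c1OC
F6 | step 6 | 1-(benzyloxy)-2-[1-(2-bromo-3,4,5,6-tetramethoxyphenoxy)ethenyl]-3-methoxybenzene | COc1cccc(OCc2ccccc2)c1C(=C)Oc1c(Br)c(OC)c(OC)c(OC)c1OC
F7 | step 8 | 2-({1-[2-(benzyloxy)-6-methoxyphenyl]ethenyl}oxy)-6-hydroxy-3,4,5-trimethoxybenzaldehyde | COc1cccc(OCc2ccccc2)c1C(=C)Oc1c(C=O)c(O)c(OC)c(OC)c1OC
F8 | step 8 | 2-(benzyloxy)-6-({1-[2-(benzyloxy)-6-methoxyphenyl]ethenyl}oxy)-3,4,5-trimethoxybenzaldehyde | COc1cccc(OCc2ccccc2)c1C(=C)Oc1c(C=O)c(OCc2ccccc2)c(OC)c(OC)c1OC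
F9 | step 8 | (2S)-5-(benzyloxy)-2-[2-(benzyloxy)-6-methoxyphenyl]-6,7,8-trimethoxy-2,3-dihydro-4H-chromen-4-one | COc1cccc(OCc2ccccc2)c1[C@@H]1CC(=O)c2c(OCc3ccccc3)c(OC)c(OC)c(OC)c2O1
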